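**Plan**
- Retrosynthesis: the C1 bromine and the CH2Br bromine are removed (Br2 addition to an exocyclic C1=CH2 alkene), the C4 chloride is traced back to a ketone and the chloroalkene to a CH2OH group. Then the C5–C6 and C1–C2 bonds are cut together as a [4+2] cycloaddition.
- Enabling feature: ring atoms C2(Cl)–C3–C4(O, later Cl)–C5(CH3)(C) are a 1-chloro-3-oxy-butadiene. C6H2–C1 is the C=C of 2-bromoacrolein, used as an allene equivalent: its Br blocks loss of HCl and its CHO becomes the exocyclic carbon.
- Forward: the diene is built from propanoyl chloride, acetylene and formaldehyde, and a temporary di-tert-butylsilylene ring locks the tetrasubstituted enol ether. The Diels–Alder step closes the only carbocycle. Then CBr–CHO becomes C=CH2, the C4 ketone becomes OH then Cl, CH2OH becomes alkyne then (Z)-chloroalkene, and Br2 is added last.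
- Stereochemistry: C5 and C2 come from the catalyst-controlled suprafacial cycloaddition of the geometry-locked diene. C4 comes from hydroxyl-directed reduction followed by SN2 inversion. The Z alkene comes from syn reduction of a chloroalkyne. C1 comes from anti addition of Br2 with axial entry of bromide.

Key step: step 4

Remark: ring atoms are cited by the locants of the target name, (1S,2R,4S,5S)-1-bromo-1-(bromomethyl)-2,4-dichloro-5-[(Z)-2-chloroethenyl]-5-methylcyclohexane; systematic names of intermediates use their own numbering.
Assumption: the (S)-configured oxazaborolidinium catalyst is taken to expose the face of bound 2-bromoacrolein that leads to (4aS,7R)-9 in the endo mode; if the opposite sense is found, the (R)-catalyst is used with no other change. Compound 10 is drawn as the open hydroxy aldehyde although it may rest partly as its bridged lactol.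

**Step 1**
Reactants: 1 propanoyl chloride; 2 acetylene
Product: 3 (E)-1-chloropent-1-en-3-one
Conditions: AlCl3, C2H2 (stream), CH2Cl2, 0 °C → rt
Reagents that add atoms: none
Why: Friedel–Crafts-type acylation of acetylene, in which the acylium ion adds to the alkyne and chloride captures the vinyl cation, should give the more stable (E)-β-chlorovinyl ketone.

**Step 2**
Reactants: 3 (E)-1-chloropent-1-en-3-one; 4 formaldehyde (monomeric, from cracked paraformaldehyde)
Product: 6 (E)-1-chloro-5-hydroxy-4-methylpent-1-en-3-one (racemic), via lithium enolate 5 (not isolated)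
Conditions: LiN(SiMe3)2, THF, −78 °C; CH2O (gas); AcOH quench at −78 °C; used crude
Reagents that add atoms: none
Why: The kinetic lithium enolate (only the ethyl CH2 is enolisable) should undergo aldol addition to formaldehyde, the new stereocentre being irrelevant because it becomes sp2 in step 3 and the cold acidic quench avoiding oxa-Michael ring closure.

**Step 3**
Reactants: 6 (E)-1-chloro-5-hydroxy-4-methylpent-1-en-3-one
Product: 7 2,2-di-tert-butyl-6-[(E)-2-chloroethenyl]-5-methyl-4H-1,3,2-dioxasiline
Conditions: t-Bu2Si(OTf)2, i-Pr2NEt, CH2Cl2, −78 → 0 °C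
Reagents that add atoms: di-tert-butylsilyl bis(trifluoromethanesulfonate), CC(C)(C)[Si](OS(=O)(=O)C(F)(F)F)(OS(=O)(=O)C(F)(F)F)C(C)(C)C
Why: Enol silylation with a silyl triflate and amine, O-silylation of the primary alcohol followed by intramolecular silylation–deprotonation of the ketone, should close the six-membered silylene ring, which holds the CH2O carbon cis to the enol oxygen and so fixes the geometry of the tetrasubstituted enol ether.

**Step 4**
Reactants: 7 2,2-di-tert-butyl-6-[(E)-2-chloroethenyl]-5-methyl-4H-1,3,2-dioxasiline; 8 2-bromoacrolein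
Product: 10 (1S,2R,5S)-1-bromo-2-chloro-5-(hydroxymethyl)-5-methyl-4-oxocyclohexane-1-carbaldehyde, via silylene cycloadduct 9 (not isolated)
Conditions: (S)-3,3-diphenyl-1-(2-methylphenyl)tetrahydro-1H,3H-pyrrolo[1,2-c][1,3,2]oxazaborole protonated with HN(SO2CF3)2 (20 mol %), 8 (1.5 equiv), CH2Cl2, −78 → −40 °C; then HF·pyridine, THF, −20 → 0 °C
Reagents that add atoms: none
Why: The catalyst-bound 2-bromoacrolein and the electron-rich 1-chloro-3-silyloxy diene 7 should combine in an asynchronous, concerted, normal-electron-demand [4π+2π] cycloaddition in which the fully substituted, nucleophilic diene terminus (C5) bonds to the acrolein CH2 (C6) and the CHCl terminus (C2) bonds to the CBr carbon (C1); HF·pyridine then protonates the silyl enol ether at C3 and removes silicon as t-Bu2SiF2 without any base, so the β-chloro ketone survives. The closest known reaction type is the oxazaborolidinium-catalysed Diels–Alder reaction of 2-bromoacrolein with 2-silyloxy dienes followed by enol ether hydrolysis (Danishefsky-type cycloaddition–hydrolysis). The cyclohexene ring closes by suprafacial [4+2] cycloaddition, both σ bonds forming on one face of each partner, and no other ring is formed. C5 and C2 are set relative to one another by the diene geometry (the silylene ring holds the CH2O carbon "outside" and the E-chlorovinyl group holds Cl "outside", so they end up cis) and absolutely by the catalyst, which shields one face of the coordinated aldehyde; the CBr centre (C1) follows from the endo orientation of CHO and is deliberately temporary, since it becomes sp2 in step 5. The step needs regioselectivity, which the 3-silyloxy ("para") and 1-chloro ("ortho") substituents and the dialkylated terminus all direct the same way; endo selectivity, because the exo adduct would lead to the enantiomeric series after step 5 and is therefore removed as a diastereomer at 10; and integrity of the allylic C2–Cl bond, which is protected by the low temperature, the weakly donating silylene oxygen and the electron-poor CBr(CHO) neighbour, while the bromine on C1 leaves no α-hydrogen for loss of HCl.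

**Step 5**
Reactants: 10 (1S,2R,5S)-1-bromo-2-chloro-5-(hydroxymethyl)-5-methyl-4-oxocyclohexane-1-carbaldehyde
Product: 13 (2S,5R)-5-chloro-2-(hydroxymethyl)-2-methyl-4-methylidenecyclohexan-1-one, via hydrazone 11 (not isolated), via vinyldiazene 12 (not isolated)
Conditions: N2H4·H2O (1.1 equiv), KOAc, AcOH, EtOH, 0 °C → rt
Reagents that add atoms: none
Why: Kishner–Leonard (Wharton-type) reductive elimination, in which the aldehyde (far more reactive than the neopentylic ketone) forms hydrazone 11, which loses HBr to vinyldiazene 12 and then N2, should leave the exocyclic methylene under buffered conditions that spare the β-chloro ketone; no stereocentre is formed.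

**Step 6**
Reactants: 13 (2S,5R)-5-chloro-2-(hydroxymethyl)-2-methyl-4-methylidenecyclohexan-1-one
Product: 14 (1R,2S,5R)-5-chloro-2-(hydroxymethyl)-2-methyl-4-methylidenecyclohexan-1-ol
Conditions: Me4NBH(OAc)3, MeCN/AcOH (1:1), −30 °C
Reagents that add atoms: none
Why: Hydroxyl-directed (Evans–Saksena) reduction delivers hydride intramolecularly to the ketone face cis to the CH2OH group, so the new alcohol at C4 should stand trans to CH2OH (1R in 14), the configuration needed for inversion in step 9.

**Step 7**
Reactants: 14 (1R,2S,5R)-5-chloro-2-(hydroxymethyl)-2-methyl-4-methylidenecyclohexan-1-ol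
Product: 15 (1R,2R,4R)-4-chloro-2-hydroxy-1-methyl-5-methylidenecyclohexane-1-carbaldehyde
Conditions: 2,2,6,6-tetramethylpiperidin-1-oxyl (10 mol %), PhI(OAc)2, CH2Cl2, rt
Reagents that add atoms: none
Why: The oxoammonium (TEMPO) oxidation is selective for the primary alcohol over the hindered secondary one and stops at the aldehyde, which has no α-hydrogen.

**Step 8**
Reactants: 15 (1R,2R,4R)-4-chloro-2-hydroxy-1-methyl-5-methylidenecyclohexane-1-carbaldehyde
Product: 16 (1R,2S,5R)-5-chloro-2-ethynyl-2-methyl-4-methylidenecyclohexan-1-ol
Conditions: dimethyl (1-diazo-2-oxopropyl)phosphonate, K2CO3, MeOH, 0 °C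
Reagents that add atoms: dimethyl (1-diazo-2-oxopropyl)phosphonate (Ohira–Bestmann reagent), CC(=O)C(=[N+]=[N-])P(=O)(OC)OC
Why: Seyferth–Gilbert homologation with the Ohira–Bestmann reagent should convert the non-enolisable aldehyde into the terminal alkyne under mild carbonate conditions at low temperature, leaving the quaternary centre untouched.

**Step 9**
Reactants: 16 (1R,2S,5R)-5-chloro-2-ethynyl-2-methyl-4-methylidenecyclohexan-1-ol
Product: 17 (1S,2S,4R)-2,4-dichloro-1-ethynyl-1-methyl-5-methylidenecyclohexane
Conditions: PPh3, CCl4, pyridine, toluene, 50 °C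
Reagents that add atoms: carbon tetrachloride, ClC(Cl)(Cl)Cl
Why: The Appel reaction replaces the axial hydroxyl by chloride through SN2 displacement with inversion, which should give the equatorial C4 chloride cis to the ethynyl group (2S in 17); the slim ethynyl group is the smallest possible neighbour on the side of the incoming chloride.

**Step 10**
Reactants: 17 (1S,2S,4R)-2,4-dichloro-1-ethynyl-1-methyl-5-methylidenecyclohexane
Product: 19 (1S,2S,4R)-2,4-dichloro-1-(chloroethynyl)-1-methyl-5-methylidenecyclohexane, via lithium acetylide 18 (not isolated)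
Conditions: n-BuLi, THF, −78 °C; then N-chlorosuccinimide, −78 → 0 °C; NH4Cl quench
Reagents that add atoms: N-chlorosuccinimide, O=C1CCC(=O)N1Cl
Why: Deprotonation of the terminal alkyne and electrophilic chlorination of lithium acetylide 18 should give the 1-chloroalkyne, the alkyl chlorides being inert to the base at −78 °C.

**Step 11**
Reactants: 19 (1S,2S,4R)-2,4-dichloro-1-(chloroethynyl)-1-methyl-5-methylidenecyclohexane
Product: 20 (1S,2S,4R)-2,4-dichloro-1-[(Z)-2-chloroethenyl]-1-methyl-5-methylidenecyclohexane
Conditions: 2-nitrobenzenesulfonylhydrazide, Et3N, THF/i-PrOH, rt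
Reagents that add atoms: none
Why: Diimide generated in the flask adds two hydrogens to the same face of the chloroalkyne (syn reduction of a 1-haloalkyne), which should give the (Z)-chloroalkene without touching the C–Cl bonds or the hindered 1,1-disubstituted alkene.

**Step 12**
Reactants: 20 (1S,2S,4R)-2,4-dichloro-1-[(Z)-2-chloroethenyl]-1-methyl-5-methylidenecyclohexane
Product: 21 (1S,2R,4S,5S)-1-bromo-1-(bromomethyl)-2,4-dichloro-5-[(Z)-2-chloroethenyl]-5-methylcyclohexane
Conditions: Br2 (1.0 equiv), CH2Cl2, −78 °C, dark
Reagents that add atoms: bromine, BrBr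
Why: Ionic anti addition of Br2 should occur only at the 1,1-disubstituted alkene (the chloroalkene is far less nucleophilic), with electrophilic bromine taken up at the CH2 terminus from the open equatorial face and bromide entering the ring carbon from the axial side, cis to the C2 chlorine, so that Br is axial (1S) and CH2Br equatorial, which is also the more stable epimer.

**Compound list**
1 | propanoyl chloride | CCC(=O)Cl | starting material
2 | acetylene | C#C | starting material
3 | (E)-1-chloropent-1-en-3-one | CCC(=O)/C=C/Cl | intermediate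
4 | formaldehyde | C=O | starting material
5 | lithium enolate of 3 (not isolated) | [Li+].CC=C([O-])/C=C/Cl | intermediate
6 | (E)-1-chloro-5-hydroxy-4-methylpent-1-en-3-one (racemic) | CC(CO)C(=O)/C=C/Cl | intermediate
7 | 2,2-di-tert-butyl-6-[(E)-2-chloroethenyl]-5-methyl-4H-1,3,2-dioxasiline | CC1=C(/C=C/Cl)O[Si](C(C)(C)C)(C(C)(C)C)OC1 | intermediate
8 | 2-bromoacrolein (2-bromoprop-2-enal) | C=C(Br)C=O | starting material
9 | (4aS,6S,7R)-6-bromo-2,2-di-tert-butyl-7-chloro-4a-methyl-4a,5,6,7-tetrahydro-4H-benzo[d][1,3,2]dioxasiline-6-carbaldehyde (silylene cycloadduct, not isolated) | C[C@@]12C[C@](Br)(C=O)[C@H](Cl)C=C1O[Si](C(C)(C)C)(C(C)(C)C)OC2 | intermediate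
10 | (1S,2R,5S)-1-bromo-2-chloro-5-(hydroxymethyl)-5-methyl-4-oxocyclohexane-1-carbaldehyde | C[C@@]1(CO)C[C@](Br)(C=O)[C@H](Cl)CC1=O | intermediate
11 | (2S,4S,5R)-4-bromo-5-chloro-4-(hydrazinylidenemethyl)-2-(hydroxymethyl)-2-methylcyclohexan-1-one (hydrazone, not isolated) | C[C@@]1(CO)C[C@](Br)(C=NN)[C@H](Cl)CC1=O | intermediate
12 | (2S,5R)-5-chloro-4-(diazenylmethylidene)-2-(hydroxymethyl)-2-methylcyclohexan-1-one (vinyldiazene, not isolated) | C[C@@]1(CO)CC(=CN=N)[C@H](Cl)CC1=O | intermediate
13 | (2S,5R)-5-chloro-2-(hydroxymethyl)-2-methyl-4-methylidenecyclohexan-1-one | C[C@@]1(CO)CC(=C)[C@H](Cl)CC1=O | intermediate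
14 | (1R,2S,5R)-5-chloro-2-(hydroxymethyl)-2-methyl-4-methylidenecyclohexan-1-ol | C[C@@]1(CO)CC(=C)[C@H](Cl)C[C@H]1O | intermediate
15 | (1R,2R,4R)-4-chloro-2-hydroxy-1-methyl-5-methylidenecyclohexane-1-carbaldehyde | C[C@@]1(C=O)CC(=C)[C@H](Cl)C[C@H]1O | intermediate
16 | (1R,2S,5R)-5-chloro-2-ethynyl-2-methyl-4-methylidenecyclohexan-1-ol | C[C@@]1(C#C)CC(=C)[C@H](Cl)C[C@H]1O | intermediate
17 | (1S,2S,4R)-2,4-dichloro-1-ethynyl-1-methyl-5-methylidenecyclohexane | C[C@@]1(C#C)CC(=C)[C@H](Cl)C[C@@H]1Cl | intermediate
18 | lithium acetylide of 17 (not isolated) | [Li+].C[C@@]1(C#[C-])CC(=C)[C@H](Cl)C[C@@H]1Cl | intermediate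
19 | (1S,2S,4R)-2,4-dichloro-1-(chloroethynyl)-1-methyl-5-methylidenecyclohexane | C[C@@]1(C#CCl)CC(=C)[C@H](Cl)C[C@@H]1Cl | intermediate
20 | (1S,2S,4R)-2,4-dichloro-1-[(Z)-2-chloroethenyl]-1-methyl-5-methylidenecyclohexane | C[C@@]1(/C=C\Cl)CC(=C)[C@H](Cl)C[C@@H]1Cl | intermediate
21 | (1S,2R,4S,5S)-1-bromo-1-(bromomethyl)-2,4-dichloro-5-[(Z)-2-chloroethenyl]-5-methylcyclohexane | C[C@@]1(/C=C\Cl)C[C@@](Br)(CBr)[C@H](Cl)C[C@@H]1Cl | target

**Totals**
Total step count: 12. Longest linear sequence: 12 steps (from propanoyl chloride).

**Steps most likely to fail**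

Step 4. What may go wrong: the "inside" methyl group slows the cycloaddition. The cationic boron Lewis acid may ionise the allylic C2–Cl bond of the adduct, causing loss or epimerisation of chloride and deactivation of the catalyst. Facial and endo control may also be incomplete. Fallback (uncatalysed cycloaddition and resolution instead of catalyst control), setting out from 7 and 8 and returning at 14: 7 and 8 are heated without Lewis acid (toluene, 60 °C) and worked up with HF·pyridine as before. This should give racemic 10, that is 10 together with its enantiomer ent-10 F2, formed through the mirror-image adduct ent-9 F1. The racemate is taken through steps 5 and 6, the mirror-image series passing through hydrazone ent-11 F3 and vinyldiazene ent-12 F4 to ent-13 F5 and ent-14 F6. The primary hydroxyl of the racemic diol is esterified with (S)-O-methylmandelic acid (dicyclohexylcarbodiimide, 4-(dimethylamino)pyridine, CH2Cl2, 0 °C). The diastereomeric esters, the (S)-O-methylmandelate of 14 F7 and the (S)-O-methylmandelate of ent-14 F8, are separated by chromatography, and F7 is cleaved with K2CO3 in MeOH to rejoin the route at 14.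

Step 9. What may go wrong: E2 elimination from the axial oxyphosphonium ion, a 1,2-shift at the neopentylic carbon, or chloride exchange and allylic transposition at the C2–Cl bond may outrun the SN2 displacement. Fallback (front-side delivery of chloride instead of backside attack), setting out from 16 and returning at 17: 16 is oxidised with Dess–Martin periodinane to (2S,5R)-5-chloro-2-ethynyl-2-methyl-4-methylidenecyclohexan-1-one F9. NaBH4 (MeOH, −40 °C) adds hydride axially, from the face of the methyl group, to give the equatorial alcohol (1S,2S,5R)-5-chloro-2-ethynyl-2-methyl-4-methylidenecyclohexan-1-ol F10. Its chlorosulfite F11 (SOCl2, CH2Cl2, 0 °C) is collapsed with catalytic TiCl4, the known stereoretentive chlorination of cyclic secondary alcohols, to give 17.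

Step 12. What may go wrong: bromide may open the bromonium ion at the CH2 terminus, or electrophilic bromine may be taken up on the axial face; both lead to the C1 epimer. Excess reagent could also attack the chloroalkene. Fallback (thermodynamic instead of kinetic control), setting out from 20 and returning at 21: the addition to 20 is run as before. The C1 epimer, (1R,2R,4S,5S)-1-bromo-1-(bromomethyl)-2,4-dichloro-5-[(Z)-2-chloroethenyl]-5-methylcyclohexane F12, is then equilibrated by the known mutarotation of vicinal dibromides (1,2-interchange of the two bromine atoms through the bromonium–bromide ion pair; 1,2-dichloroethane, 60 °C). This inverts C1 and should drain F12 into the more stable 21, in which CH2Br, CH3 and both ring chlorines are equatorial.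

**Further compounds**
F1 | step 4 | ent-9, (4aR,6R,7S)-6-bromo-2,2-di-tert-butyl-7-chloro-4a-methyl-4a,5,6,7-tetrahydro-4H-benzo[d][1,3,2]dioxasiline-6-carbaldehyde | C[C@]12C[C@@](Br)(C=O)[C@@H](Cl)C=C1O[Si](C(C)(C)C)(C(C)(C)C)OC2
F2 | step 4 | ent-10, (1R,2S,5R)-1-bromo-2-chloro-5-(hydroxymethyl)-5-methyl-4-oxocyclohexane-1-carbaldehyde | C[C@]1(CO)C[C@@](Br)(C=O)[C@@H](Cl)CC1=O
F3 | step 4 | ent-11, hydrazone of F2 | C[C@]1(CO)C[C@@](Br)(C=NN)[C@@H](Cl)CC1=O
F4 | step 4 | ent-12, (2R,5S)-5-chloro-4-(diazenylmethylidene)-2-(hydroxymethyl)-2-methylcyclohexan-1-one | C[C@]1(CO)CC(=CN=N)[C@@H](Cl)CC1=O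
F5 | step 4 | ent-13, (2R,5S)-5-chloro-2-(hydroxymethyl)-2-methyl-4-methylidenecyclohexan-1-one | C[C@]1(CO)CC(=C)[C@@H](Cl)CC1=O
F6 | step 4 | ent-14, (1S,2R,5S)-5-chloro-2-(hydroxymethyl)-2-methyl-4-methylidenecyclohexan-1-ol | C[C@]1(CO)CC(=C)[C@@H](Cl)C[C@@H]1O
F7 | step 4 | (S)-O-methylmandelate of 14 (ester of the primary hydroxyl) | C[C@@]1(COC(=O)[C@@H](OC)c2ccccc2)CC(=C)[C@H](Cl)C[C@H]1O
F8 | step 4 | (S)-O-methylmandelate of ent-14 (ester of the primary hydroxyl) | C[C@]1(COC(=O)[C@@H](OC)c2ccccc2)CC(=C)[C@@H](Cl)C[C@@H]1O
F9 | step 9 | (2S,5R)-5-chloro-2-ethynyl-2-methyl-4-methylidenecyclohexan-1-one | C[C@@]1(C#C)CC(=C)[C@H](Cl)CC1=O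
F10 | step 9 | (1S,2S,5R)-5-chloro-2-ethynyl-2-methyl-4-methylidenecyclohexan-1-ol | C[C@@]1(C#C)CC(=C)[C@H](Cl)C[C@@H]1O
F11 | step 9 | chlorosulfite of F10 | C[C@@]1(C#C)CC(=C)[C@H](Cl)C[C@@H]1OS(Cl)=O
F12 | step 12 | (1R,2R,4S,5S)-1-bromo-1-(bromomethyl)-2,4-dichloro-5-[(Z)-2-chloroethenyl]-5-methylcyclohexane | C[C@@]1(/C=C\Cl)C[C@](Br)(CBr)[C@H](Cl)C[C@@H]1Cl
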